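**Retrosynthetic overview**

1. Only one ring is built, the 1,4-dioxane ring, and it is built last; both benzene rings are bought.
2. Quinone fragment: from 4-allyl-2,6-dimethoxyphenol 1 comes 5-allyl-3-methoxy-1,2-benzoquinone 2 by oxidative demethylation.
3. Alkene fragment: from (E)-2,6-dimethoxy-4-(prop-1-enyl)phenol 3 comes its TBS ether 4.
4. Key disconnection: both C–O bonds of the dioxane ring (O1–C2 and O4–C3) are cut together, so the silyl-protected benzodioxane 5 comes from 2 + 4 by a catalytic enantioselective oxa-[4+2] cycloaddition that sets both stereocentres.
5. 5 is desilylated in the same flask to the target 6.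

Assumption: 3 is bought as the (E)-isomer (flavour-grade material is predominantly trans; any (Z)-isomer is removed by chromatography of 4).

**Route**

Step 1
Reactants: 1 4-allyl-2,6-dimethoxyphenol (methoxyeugenol)
Product: 2 5-allyl-3-methoxycyclohexa-3,5-diene-1,2-dione (5-allyl-3-methoxy-1,2-benzoquinone)
Conditions: NaIO4 (1.2 equiv), AcOH–H2O (1:1), 0 °C, 15 min; extracted into cold CH2Cl2, dried, used the same day as a titrated solution
Reagents that add atoms: sodium periodate, [Na+].[O-]I(=O)(=O)=O (gives the new carbonyl oxygen; if the ring carbon is attacked by solvent instead, that oxygen is from water, O)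
Why: Adler-type periodate oxidation of a 2-methoxyphenol, in which the ring carbon carrying a methoxy group ortho to the OH is oxidised and methanol is expelled; the two ortho positions are equivalent and the para position is blocked by the allyl group, so one o-quinone results, the terminal alkene is inert to periodate alone, and no stereocentre is formed.

Step 2
Reactants: 3 2,6-dimethoxy-4-[(E)-prop-1-en-1-yl]phenol
Product: 4 tert-butyl{2,6-dimethoxy-4-[(E)-prop-1-en-1-yl]phenoxy}dimethylsilane
Conditions: TBSCl (1.3 equiv), imidazole (2.5 equiv), DMF, 40 °C
Reagents that add atoms: tert-butyldimethylsilyl chloride (TBSCl), CC(C)(C)[Si](C)(C)Cl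
Why: Imidazole-promoted silylation of a phenol (Corey protocol) caps the acidic, easily oxidised OH, which would otherwise give phenoxyl-radical and quinone-methide coupling with 2 and bind the copper catalyst, while the ring stays electron-rich and the (E)-alkene is untouched.

Step 3
Reactants: 2 5-allyl-3-methoxy-1,2-benzoquinone; 4 tert-butyl{2,6-dimethoxy-4-[(E)-prop-1-en-1-yl]phenoxy}dimethylsilane
Product: 6 4-[(2R,3R)-7-allyl-5-methoxy-3-methyl-2,3-dihydro-1,4-benzodioxin-2-yl]-2,6-dimethoxyphenol, via silyl-protected cycloadduct 5 (not isolated)
Conditions: Cu(OTf)2 (10 mol%), (R,R)-t-Bu-box [2,2'-(propane-2,2-diyl)bis((4R)-4-tert-butyl-4,5-dihydrooxazole)] (11 mol%), 4 Å MS, CH2Cl2, −40 to −20 °C, 4 (1.2 equiv), slow addition of 2 (1.0 equiv), 12 h; then TBAF (1.5 equiv), AcOH (1.5 equiv), THF, 0 °C, 30 min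
Reagents that add atoms: none
Why: Proposed new method: an enantioselective inverse-electron-demand oxa-Diels–Alder reaction in which quinone 2, chelated through both carbonyl oxygens to the square-planar divalent copper bis(oxazoline) complex (LUMO lowered, geometry fixed), serves as the O=C–C=O heterodiene for the electron-rich (E)-alkene 4: the nucleophilic methyl-bearing alkene carbon bonds to the oxygen of the more electrophilic carbonyl next to the methoxy group (the other carbonyl is a doubly vinylogous ester of that methoxy group and is further deactivated by the allyl-bearing carbon), the benzylic carbon closes on the second oxygen with aromatisation as the driving force, suprafacial addition across the (E)-alkene gives the trans ring, and the tert-butyl groups of the (R,R)-ligand block the exo position over one oxygen on each quinone face so that both allowed approaches give the same (2R,3R) product (sense taken from this quadrant model and to be confirmed by CD and chiral HPLC, the (S,S)-ligand giving the antipode); the closest known reaction types are the thermal racemic [4+2] cycloaddition of o-quinones with electron-rich alkenes and Cu(OTf)2–bis(oxazoline)-catalysed hetero-Diels–Alder reactions of chelating 1,2-dicarbonyl compounds, while the buffered fluoride added afterwards only cleaves the aryl silyl ether and leaves the allyl group and both stereocentres untouched.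

**Compound list**

1 | 4-allyl-2,6-dimethoxyphenol | C=CCc1cc(OC)c(O)c(OC)c1 | starting material
2 | 5-allyl-3-methoxycyclohexa-3,5-diene-1,2-dione | C=CCC1=CC(=O)C(=O)C(OC)=C1 | intermediate
3 | 2,6-dimethoxy-4-[(E)-prop-1-en-1-yl]phenol | C/C=C/c1cc(OC)c(O)c(OC)c1 | starting material
4 | tert-butyl{2,6-dimethoxy-4-[(E)-prop-1-en-1-yl]phenoxy}dimethylsilane | C/C=C/c1cc(OC)c(O[Si](C)(C)C(C)(C)C)c(OC)c1 | intermediate
5 | tert-butyl{4-[(2R,3R)-7-allyl-5-methoxy-3-methyl-2,3-dihydro-1,4-benzodioxin-2-yl]-2,6-dimethoxyphenoxy}dimethylsilane | C=CCc1cc(OC)c2c(c1)O[C@H](c1cc(OC)c(O[Si](C)(C)C(C)(C)C)c(OC)c1)[C@@H](C)O2 | intermediate (not isolated)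
6 | 4-[(2R,3R)-7-allyl-5-methoxy-3-methyl-2,3-dihydro-1,4-benzodioxin-2-yl]-2,6-dimethoxyphenol | C=CCc1cc(OC)c2c(c1)O[C@H](c1cc(OC)c(O)c(OC)c1)[C@@H](C)O2 | target

**Step count and risk**

Total steps: 3. Longest linear sequence: 2 steps (1 → 2 → 6, or equally 3 → 4 → 6).

The route has three steps, so all three are listed. Order of risk: step 3, then step 1, then step 2.

Step 1 (lability of quinone 2). The quinone may dimerise, tautomerise through its allyl group or over-oxidise in the aqueous oxidant. The fallback sets out from 1 and comes back at 2. It separates demethylation from oxidation. Chelation-directed mono-demethylation of 1 (AlCl3, pyridine, CH2Cl2, 40 °C) gives 5-allyl-3-methoxybenzene-1,2-diol F1, a storable catechol. F1 is dehydrogenated under anhydrous conditions just before use (Ag2O, Na2SO4, Et2O, 0 °C, 10 min, filtration), and the filtrate is the solution of 2 for step 3.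

Step 2 (lowest risk). The doubly ortho-substituted phenol may silylate slowly, and 3 is air-sensitive and may carry (Z)-isomer, which would give the cis ring in step 3. The fallback sets out from 1 and comes back at 4. It moves the protection to the robust allyl isomer and makes the propenyl group afterwards. Silylation of 1 (TBSOTf, 2,6-lutidine, CH2Cl2, 0 °C) gives tert-butyl(4-allyl-2,6-dimethoxyphenoxy)dimethylsilane F2. Ruthenium-hydride isomerisation of the allyl group (RuHCl(CO)(PPh3)3, 1 mol%, toluene, 80 °C) then gives the conjugated (E)-alkene 4 with high E selectivity.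

Step 3 (proposed new step). Possible failures:
- the quinone reacts as a carbodiene and gives a bicyclo[2.2.2]octenedione;
- the alkene attacks a ring carbon of the quinone instead of oxygen;
- the quinone dimerises;
- inner-sphere electron transfer gives racemic product;
- the regiochemistry or the ee is poor;
- the fluoride treatment partly epimerises C2 through a quinone methide (the cis epimer is separable and C3, hence the ee, is unaffected).

The fallback uses known chemistry. It sets out from 1 and 3 and comes back at 6. 1 is mono-demethylated to 5-allyl-3-methoxybenzene-1,2-diol F1 as in the fallback to step 1. F1 and unprotected 3 are cross-coupled oxidatively with Ag2O (benzene–acetone, rt, dark). This is the biomimetic route to eusiderin-type benzodioxanes: β–O coupling, then ring closure of the quinone methide by the neighbouring phenol, trans favoured. After chromatographic removal of the cis isomer, the regioisomer and dehydrodimers of 3, it gives racemic trans-4-(7-allyl-5-methoxy-3-methyl-2,3-dihydro-1,4-benzodioxin-2-yl)-2,6-dimethoxyphenol F3. Preparative chiral SFC (amylose tris(3,5-dimethylphenylcarbamate) phase, CO2–MeOH) then delivers the (2R,3R)-enantiomer 6, assigned by CD. The yield is low, but the sequence is short and gives the target directly with the phenol free.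

**Further compounds**

F1 | step 1 | 5-allyl-3-methoxybenzene-1,2-diol | C=CCc1cc(O)c(O)c(OC)c1
F2 | step 2 | tert-butyl(4-allyl-2,6-dimethoxyphenoxy)dimethylsilane | C=CCc1cc(OC)c(O[Si](C)(C)C(C)(C)C)c(OC)c1
F3 | step 3 | racemic trans-4-(7-allyl-5-methoxy-3-methyl-2,3-dihydro-1,4-benzodioxin-2-yl)-2,6-dimethoxyphenol (1:1 mixture of the (2R,3R)- and (2S,3S)-enantiomers) | C=CCc1cc(OC)c2c(c1)O[C@H](c1cc(OC)c(O)c(OC)c1)[C@@H](C)O2.C=CCc1cc(OC)c2c(c1)O[C@@H](c1cc(OC)c(O)c(OC)c1)[C@H](C)O2
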